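Prostanoid numbering (C1 = ester carbon, C20 = chain end) is used. The cyclopentenone ring C8–C12 is split into two C10 halves. C11–C12 is a 2-oxoaldehyde with its aldehyde masked as gem-diacetate (5). C8–C9–C10 is the 1,3-dinucleophile latent in enynoyl bromo ylide 13. In one flask a chiral copper hydride converts the C7≡C8 alkyne into an allenolate and C8 adds to the C12 ketone. The alkoxide then pulls one acetyl group over from C11, creating the tertiary acetate and freeing the aldehyde, and ylide carbon C10 closes the ring by Wittig reaction. Exploited features: the vicinal C12–OAc/C11–H pair of the ring and the (7Z)-alkylidene at C8.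

Key step: step 8

Assumption: the sense of induction of the copper–bisphosphine allenolate on ketone 5 cannot be predicted with certainty. Whichever DTBM-SEGPHOS antipode favours the (12R) product in a trial run is taken.

Step 1
Reactants: 1 (Z)-non-3-en-1-ol
Product: 2 (Z)-non-3-enoic acid
Conditions: TEMPO (10 mol %), PhI(OAc)2 (2.2 equiv), MeCN/H2O 1:1, 0 °C to rt
Reagents that add atoms: water, O
Why: The TEMPO/iodine(III) oxidation of a primary alcohol (oxoammonium oxidation via the aldehyde hydrate) runs near neutral pH, so the skipped (Z)-alkene should neither migrate into conjugation nor isomerise; no stereocentre is formed.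

Step 2
Reactants: 2 (Z)-non-3-enoic acid
Product: 4 (Z)-1-diazodec-4-en-2-one, via (Z)-non-3-enoyl chloride 3 (not isolated)
Conditions: (COCl)2 (1.2 equiv), DMF (cat.), CH2Cl2, 0 °C to rt, evaporate; CH2N2 (3 equiv, from Diazald), Et2O, 0 °C
Reagents that add atoms: diazomethane, C=[N+]=[N-]; oxalyl chloride, O=C(Cl)C(=O)Cl (chlorine of 3 only)
Why: Acylation of diazomethane by an acid chloride (first stage of the Arndt–Eistert sequence) needs no amine base because excess diazomethane takes up HCl, so ketene formation and alkene migration in the β,γ-unsaturated acyl unit should be avoided; no stereocentre is formed.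

Step 3
Reactants: 4 (Z)-1-diazodec-4-en-2-one
Product: 5 (Z)-2-oxodec-4-ene-1,1-diyl diacetate
Conditions: Pb(OAc)4 (1.05 equiv), CH2Cl2, −20 to 0 °C; filtration through neutral silica
Reagents that add atoms: lead(IV) acetate, CC(=O)O[Pb](OC(C)=O)(OC(C)=O)OC(C)=O
Why: In this oxidative gem-diacetoxylation of a diazo carbon with lead(IV) acetate the nucleophilic diazo carbon is plumbylated, acetate displaces nitrogen and reductive loss of lead(II) brings in the second acetate, which should be far faster at low temperature than any attack of Pb(IV) on the isolated (Z)-alkene; C11 carries two equal acetoxy groups and is no stereocentre.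

Step 4
Reactants: 6 methyl hex-5-ynoate
Product: 8 methyl (E)-6-iodohex-5-enoate, via (E)-alkenylzirconocene chloride 7 (not isolated)
Conditions: Cp2Zr(H)Cl (1.15 equiv), THF, rt, dark; I2 (1.1 equiv), 0 °C
Reagents that add atoms: iodine, II; Cp2Zr(H)Cl, [H][Zr](Cl)(C1C=CC=C1)C1C=CC=C1 (zirconocene unit of 7 only)
Why: In this hydrozirconation–iodinolysis, syn addition of Zr–H with zirconium at the alkyne terminus and iodination with retention fix the (5E) geometry, and the terminal alkyne should react faster than the methyl ester.

Step 5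
Reactants: 8 methyl (E)-6-iodohex-5-enoate, 9 propiolic acid
Product: 10 (E)-9-methoxy-9-oxonon-4-en-2-ynoic acid
Conditions: PdCl2(PPh3)2 (5 mol %), dppb (10 mol %), DBU (2.5 equiv), DMSO, 25 °C; citric acid work-up
Reagents that add atoms: none
Why: The copper-free Sonogashira coupling of propiolic acid (as its carboxylate) proceeds with retention of the alkenyl iodide geometry, and at room temperature without copper the decarboxylation of the alkynoic acid should stay slow.

Step 6
Reactants: 10 (E)-9-methoxy-9-oxonon-4-en-2-ynoic acid
Product: 12 methyl (E)-9-oxo-10-(triphenyl-λ5-phosphanylidene)dec-5-en-7-ynoate, via enynoyl chloride 11 (not isolated)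
Conditions: 1-chloro-N,N,2-trimethylprop-1-en-1-amine (1.1 equiv), CH2Cl2, 0 °C; added to Ph3P=CH2 [MePPh3Br (2.2 equiv), n-BuLi (2.1 equiv), THF, 0 °C] at −78 °C, then to −20 °C
Reagents that add atoms: methyltriphenylphosphonium bromide, C[P+](c1ccccc1)(c1ccccc1)c1ccccc1.[Br-]; 1-chloro-N,N,2-trimethylprop-1-en-1-amine, CC(C)=C(Cl)N(C)C (chlorine of 11 only)
Why: C-acylation of methylenetriphenylphosphorane by an alkynoyl chloride followed by transylidation with the second equivalent of ylide gives the stabilised acyl ylide, the neutral chloroenamine avoids HCl addition to the ynoic acid, and at −78 °C the acid chloride should outrun the methyl ester.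

Step 7
Reactants: 12 methyl (E)-9-oxo-10-(triphenyl-λ5-phosphanylidene)dec-5-en-7-ynoate
Product: 13 methyl (E)-10-bromo-9-oxo-10-(triphenyl-λ5-phosphanylidene)dec-5-en-7-ynoate
Conditions: NBS (1.0 equiv), CH2Cl2, −40 to 0 °C; aq. K2CO3 wash
Reagents that add atoms: N-bromosuccinimide, O=C1CCC(=O)N1Br
Why: In this electrophilic halogenation of a stabilised ylide the ylide carbon is by far the most nucleophilic site and the bromophosphonium ion is deprotonated again by succinimide anion, so enyne and ester should stay untouched.

Step 8
Reactants: 13 methyl (E)-10-bromo-9-oxo-10-(triphenyl-λ5-phosphanylidene)dec-5-en-7-ynoate, 5 (Z)-2-oxodec-4-ene-1,1-diyl diacetate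
Product: 17 methyl (5E,7Z)-7-[(2R)-2-acetoxy-4-bromo-2-[(Z)-oct-2-en-1-yl]-5-oxocyclopent-3-en-1-ylidene]hept-5-enoate, via copper(I) allenolate 14 (not isolated), via copper(I) aldolate 15 (not isolated), via acetoxy aldehyde ylide 16 (not isolated)
Conditions: CuOAc (1.05 equiv), DTBM-SEGPHOS (1.1 equiv, handedness selected for 12R in 17), (EtO)2MeSiH (1.0 equiv), toluene, rt, 30 min; 13 (1.0 equiv), −40 °C; 5 (1.2 equiv), −78 to −20 °C; then 40 °C
Reagents that add atoms: copper(I) acetate, CC(=O)[O-].[Cu+] (copper of 14 and 15 only)
Why: Proposed new method: the ligated copper hydride adds H to C7 and Cu to C8/O9 of the ynone of 13 (conjugate hydrocupration, the acyl ylide being an acceptor of about ynoate strength), allenolate 14 adds through C8 to the ketone of 5, the tertiary copper alkoxide 15 attacks the neighbouring acetate through a five-membered cyclic intermediate, the hemiacetal alkoxide so formed expels acetate to give the non-enolisable aldehyde 16, and the restored stabilised ylide carbon C10 olefinates C11. The closest known reaction types are the copper hydride reductive aldol reaction of ynones and enoates with ketones (enantioselective with Cu–bisphosphine complexes), the (3+2) annulation of γ-anions of 2-oxoalkylidene phosphoranes with 1,2-dicarbonyl compounds by aldol addition plus intramolecular Wittig reaction, and the 1,2 O-to-O acyl shift of vicinal hydroxy esters, while their union, the gem-diacetate as a self-unmasking aldehyde and the bromo ylide as spectator are new. The only ring closes in the Wittig stage by 5-exo-trig attack of C10 on the C11 aldehyde and collapse of the oxaphosphetane, so the ring alkene can only be cis. The single stereocentre C12 is set in the aldol stage by the C2-symmetric bisphosphine on copper, which must tell the CH(OAc)2 arm from the CH2-alkenyl arm of the ketone in a closed six-membered transition state, and it cannot be lost later because the acyl shift makes the addition irreversible and C12 bears no hydrogen. The (7Z) geometry follows from syn H–Cu addition with retention, or equally from attack of the O-bound allenolate on the side of the C7 hydrogen, both of which place C12 cis to H7. Chemoselectivity rests on the order of addition (all hydride is consumed before 5 enters, so 5, 16 and 17 never meet a reductant), on the masked aldehyde (C8 finds only the ketone) and on the low basicity of the copper enolate toward the doubly activated C13 methylene group.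

Compound list
1 | (Z)-non-3-en-1-ol | CCCCC/C=C\CCO | starting material
2 | (Z)-non-3-enoic acid | CCCCC/C=C\CC(=O)O | intermediate
3 | (Z)-non-3-enoyl chloride (not isolated) | CCCCC/C=C\CC(=O)Cl | intermediate
4 | (Z)-1-diazodec-4-en-2-one | CCCCC/C=C\CC(=O)C=[N+]=[N-] | intermediate
5 | (Z)-2-oxodec-4-ene-1,1-diyl diacetate (C11–C20 half) | CCCCC/C=C\CC(=O)C(OC(C)=O)OC(C)=O | intermediate
6 | methyl hex-5-ynoate | COC(=O)CCCC#C | starting material
7 | chlorobis(cyclopentadienyl)[(E)-6-methoxy-6-oxohex-1-enyl]zirconium (not isolated, Cp drawn η1) | COC(=O)CCC/C=C/[Zr](Cl)(C1C=CC=C1)C1C=CC=C1 | intermediate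
8 | methyl (E)-6-iodohex-5-enoate | COC(=O)CCC/C=C/I | intermediate
9 | propiolic acid | C#CC(=O)O | starting material
10 | (E)-9-methoxy-9-oxonon-4-en-2-ynoic acid | COC(=O)CCC/C=C/C#CC(=O)O | intermediate
11 | methyl (E)-9-chloro-9-oxonon-5-en-7-ynoate (not isolated) | COC(=O)CCC/C=C/C#CC(=O)Cl | intermediate
12 | methyl (E)-9-oxo-10-(triphenyl-λ5-phosphanylidene)dec-5-en-7-ynoate | COC(=O)CCC/C=C/C#CC(=O)C=P(c1ccccc1)(c1ccccc1)c1ccccc1 | intermediate
13 | methyl (E)-10-bromo-9-oxo-10-(triphenyl-λ5-phosphanylidene)dec-5-en-7-ynoate (C1–C10 half) | COC(=O)CCC/C=C/C#CC(=O)C(Br)=P(c1ccccc1)(c1ccccc1)c1ccccc1 | intermediate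
14 | copper(I) allenolate of 13 with H at C7 and C7=C8=C9–OCu (not isolated, bisphosphine omitted) | COC(=O)CCC/C=C/C=C=C(O[Cu])C(Br)=P(c1ccccc1)(c1ccccc1)c1ccccc1 | intermediate
15 | copper(I) (12S)-alkoxide from addition of C8 of 14 to the ketone of 5, (5E,7Z,14Z), gem-diacetate intact (not isolated, bisphosphine omitted) | CCCCC/C=C\C[C@@](O[Cu])(C(OC(C)=O)OC(C)=O)/C(=C/C=C/CCCC(=O)OC)C(=O)C(Br)=P(c1ccccc1)(c1ccccc1)c1ccccc1 | intermediate
16 | (12S)-12-acetoxy-11-aldehyde still carrying the C10 bromo ylide, (5E,7Z,14Z) (not isolated) | CCCCC/C=C\C[C@@](OC(C)=O)(C=O)/C(=C/C=C/CCCC(=O)OC)C(=O)C(Br)=P(c1ccccc1)(c1ccccc1)c1ccccc1 | intermediate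
17 | methyl (5E,7Z)-7-[(2R)-2-acetoxy-4-bromo-2-[(Z)-oct-2-en-1-yl]-5-oxocyclopent-3-en-1-ylidene]hept-5-enoate | CCCCC/C=C\C[C@@]1(OC(C)=O)C=C(Br)C(=O)/C1=C\C=C\CCCC(=O)OC | target

Total step count: 8. Longest linear sequence: 5 (steps 4 to 8).

Steps most likely to fail

1. Step 8.
- What may go wrong: hydrocupration of the electron-rich ynone may be slow or wrongly oriented. Proton transfer from C13 of 5 may quench the allenolate. Facial selection at the ketone may be poor. The bromo ylide may close the ring too slowly.
- The fallback uses known reaction types only. The two ring bonds are then made one after the other and the α-chain is attached last. It sets out from 5 and 8 and comes back at 17.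
- Mild hydrolysis of 5 (NaHCO3, THF/H2O, 0 °C) gives (Z)-2-oxodec-4-enal F1.
- Commercial 1-(triphenylphosphoranylidene)propan-2-one and NBS give 1-bromo-1-(triphenyl-λ5-phosphanylidene)propan-2-one F2. This olefinates only the aldehyde of F1, giving (3Z,7Z)-3-bromotrideca-3,7-diene-2,5-dione F3.
- Irradiation (365 nm) in the presence of Et3N equilibrates the bromoalkene, and the isomer with cis acyl groups closes by intramolecular aldol addition. HPLC on a chiral phase then delivers (S)-2-bromo-4-hydroxy-4-[(Z)-oct-2-en-1-yl]cyclopent-2-en-1-one F4, which has the same spatial arrangement as C12 of 17.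
- Palladium-catalysed formylation of 8 (CO, Bu3SnH) gives methyl (E)-7-oxohept-5-enoate F5.
- The dianion of F4 (LDA, 2.1 equiv, −78 °C) adds to F5 to give the C7-hydroxy aldol adduct F6, and Ac2O/DMAP gives the 7,12-diacetate F7.
- DBU removes the C7 acetate (E1cB) to give 17 beside its (7E) isomer, which is separated and re-equilibrated by light.

2. Step 3.
- What may go wrong: Pb(IV) may attack the alkene or the acidic C13 position, or the α-acetoxy organolead intermediate may collapse by a 1,2-shift instead of taking up acetate.
- The fallback sets out from 4 and comes back at 5. Iodine (1.0 equiv, CH2Cl2, 0 °C) converts the diazo carbon into (Z)-1,1-diiododec-4-en-2-one F8. Silver acetate (2.2 equiv, AcOH, rt) then exchanges both iodides for acetate.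

3. Step 6.
- What may go wrong: the non-stabilised ylide may add in conjugate fashion to the enynoyl chloride or attack the methyl ester, and the acid chloride may oligomerise.
- The fallback sets out from 8 and comes back at 12, so steps 5 and 6 are not needed. The ylide is made first on a simple alkyne and the enyne bond last.
- Commercial 3-(trimethylsilyl)propiolic acid is activated with the chloroenamine and acylates Ph3P=CH2 to give 1-(triphenyl-λ5-phosphanylidene)-4-(trimethylsilyl)but-3-yn-2-one F9.
- K2CO3/MeOH removes silicon to give 1-(triphenyl-λ5-phosphanylidene)but-3-yn-2-one F10.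
- Sonogashira coupling of F10 with 8 (PdCl2(PPh3)2, CuI, Et3N, THF, rt) gives 12.

Further compounds
F1 | step 8 | (Z)-2-oxodec-4-enal | CCCCC/C=C\CC(=O)C=O
F2 | step 8 | 1-bromo-1-(triphenyl-λ5-phosphanylidene)propan-2-one | CC(=O)C(Br)=P(c1ccccc1)(c1ccccc1)c1ccccc1
F3 | step 8 | (3Z,7Z)-3-bromotrideca-3,7-diene-2,5-dione | CC(=O)/C(Br)=C/C(=O)C/C=C\CCCCC
F4 | step 8 | (S)-2-bromo-4-hydroxy-4-[(Z)-oct-2-en-1-yl]cyclopent-2-en-1-one | CCCCC/C=C\C[C@@]1(O)C=C(Br)C(=O)C1
F5 | step 8 | methyl (E)-7-oxohept-5-enoate | COC(=O)CCC/C=C/C=O
F6 | step 8 | C7-hydroxy aldol adduct of F4 and F5 (C12 as in 17, mixture at C7 and C8) | CCCCC/C=C\C[C@@]1(O)C=C(Br)C(=O)C1C(O)/C=C/CCCC(=O)OC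
F7 | step 8 | 7,12-diacetate of F6 | CCCCC/C=C\C[C@@]1(OC(C)=O)C=C(Br)C(=O)C1C(OC(C)=O)/C=C/CCCC(=O)OC
F8 | step 3 | (Z)-1,1-diiododec-4-en-2-one | CCCCC/C=C\CC(=O)C(I)I
F9 | step 6 | 1-(triphenyl-λ5-phosphanylidene)-4-(trimethylsilyl)but-3-yn-2-one | C[Si](C)(C)C#CC(=O)C=P(c1ccccc1)(c1ccccc1)c1ccccc1
F10 | step 6 | 1-(triphenyl-λ5-phosphanylidene)but-3-yn-2-one | C#CC(=O)C=P(c1ccccc1)(c1ccccc1)c1ccccc1
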